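Ash stops climbing in target sooner than elm, at 8.00 h against 60.0 h, taking the first reading on each plateau.

all flasks: partner A 0.0732 M; partner B 0.0732 M
- elm: substrate 0.061 M; protic impurity 1.5 mM; temperature 35 °C; run made earlier
- ash: substrate 0.061 M; protic impurity 6.1 mM; temperature 70 °C; run made earlier
- alder: substrate 0.030 M; protic impurity 3.05 mM; temperature 35 °C; run made earlier
- dusk: substrate 0.061 M; protic impurity 3.05 mM; temperature 100 °C; time 5.0 h
- noon: substrate 0.061 M; protic impurity 3.05 mM; temperature 40 °C; time 5.0 h
- summer: substrate 0.061 M; protic impurity 3.05 mM; temperature 70 °C; time 5.0 h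

- elm (time / h: target / %, homo product / %): 30.0: 14.4, 1.8; 60.0: 24.3, 4.7; 96.0: 25.2, 5.2; 120: 26.3, 5.4
- ash (time / h: target / %, homo product / %): 2.00: 10.4, 1.8; 4.00: 16.5, 4.5; 8.00: 22.9, 9.8; 20.0: 23.9, 18.1
- alder (time / h: target / %, homo product / %): 10.0: 5.4, 1.4; 25.0: 24.6, 1.9; 50.0: 51.8, 1.7; 120: 84.2, 2.0

(each reading ± 1 percentage point)

- in percentages every species weighs as the substrate in it: one homo product counts as two
- what was read earlier has a scatter of 1 percentage point, one standard deviation

* the flask with the highest share of target in all that became target or homo product ("all alike" if they lie within 1.5 percentage points) (dusk / noon / summer / all alike)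
* share of target in all that became target or homo product, dusk
* share of target in all that became target or homo product, noon
* share of target in all that became target or homo product, summer

Two times matter: the stall time and the time asked. In ash the share of target (the selectivity) already falls before the stall, from 85.2% at 2.00 h to 70.0% at 8.00 h. It goes on falling past the stall, to 56.9% at 20.0 h, while its target moves by 1 percentage point. So in ash the share is higher the earlier the reading.

The two stalls, read as one Arrhenius line, give 50.6 kJ mol⁻¹. That is a coarse reading, and it sets aside that ash held more impurity than elm. Noon should then stall at 43.8 h, so its value is 0.114: this is the stall fraction, the asked time over the stall time at the flask's temperature, a reduced time. Summer has 0.625 and dusk 2.60.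

My reckoning follows. Noon, well before its stall, should at least match elm's early 88.9%. Summer, between ash's readings, comes to 76.4%. Dusk, past its stall and hotter than ash, should lie below 56.9%. So I put noon first.

The forecast puts summer first, with dusk 55% (42% to 68%), noon 72% (52% to 88%) and summer 79% (71% to 86%), and it calls noon “still near the end of induction”.

The flask gives dusk 49.0%, noon 89.7% and summer 77.4%, so noon leads.

    substrate + partner B → open intermediate (k = 0.860 M⁻¹ min⁻¹, Ea = 64.0 kJ mol⁻¹)
    partner B + partner A → second intermediate (k = 0.0987 M⁻¹ min⁻¹, Ea = 66.0 kJ mol⁻¹)
    open intermediate + second intermediate → target (k = 0.173 M⁻¹ min⁻¹, Ea = 53.0 kJ mol⁻¹)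
    2 open intermediate → homo product (k = 0.00388 M⁻¹ min⁻¹, Ea = 78.0 kJ mol⁻¹)
    partner B + protic impurity → quenched reagent (k = 6.02 M⁻¹ min⁻¹, Ea = 61.0 kJ mol⁻¹)
    (constants at 70 °C)

In noon at 1.18 h, the half-life of partner B by the step to second intermediate is 15 h, longer than the 5.0 h asked. At 5.00 h noon holds 64.9% as open intermediate against 2.13% as target, at a stall fraction of 0.114. The neighbour like noon but kept at 25 °C has a stall fraction of 0.0430 and gives 92.3%.

The numbers in the tables are simulated on assumed constants, noise included.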